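Everything rests on cutting the C1'–C6' bond of ring C. Ring C is a resorcinol, that is a folded 1,3,5-tricarbonyl chain in which C1' lies between the C2' carbonyl and the ketone that joins it to C2 of ring A; the key step exploits exactly this doubly activated C1'. Carbons C2'–C6' are therefore carried as a 2,6-disubstituted 4-pyrone, 22, with a CH2–CO–naphthyl arm (the fully methylated ring A/B unit) and a triisopropylsilyloxymethyl arm. Hydroxide opens the pyrone and an aldol of C1' onto the C6' carbonyl builds ring C around the hindered ketone in one operation. The 4-hydroxy-2-pyrone is then grown from the C6' CH2O carbon and ring B is unmasked last.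

Key step: step 14

Numbering used: naphthalene C1 (methyl), C2 (ketone), C3 (oxygen), C5 and C8 (quinone carbonyls), C6 (oxygen); ring A = C1–C4, C4a, C8a; ring B = C4a–C8a; ring C = C1'–C6' with C1' on the ketone, oxygen at C2' and C4', CH2 at C6'.

Remark on the chemistry: the ring-opened pyrone is a 1,3,5,7-tetraketone (the naphthyl ketone included), so C3' and C5' are doubly activated as well as C1'. Selectivity for C1' therefore rests on ring size and on the hindrance of the naphthyl ketone, as argued in step 14.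

Design remark: the oxygen on the C6' arm is protected as a triisopropylsilyl ether, not as a benzyl ether, for three reasons.
- After ring C forms, this oxygen sits on a benzylic carbon, so hydrogenolysis or a Lewis acid could not tell the two C–O bonds of a benzyl ether apart, whereas Si–O is cut by fluoride alone.
- The bulky silyl group shields the CH2O protons during lateral lithiation of the pyrone, and a silyl ether cannot undergo the [1,2]-Wittig shift open to a benzyl ether.
- The group is inert to hydroxide and further disfavours an aldol from the CH2O carbon.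

Ring C phenols are capped as methyl ethers, so that one BBr3 treatment at the end removes all six methyl groups.

Assumption: compounds 1, 7, 14 and 16 are commercial; no compound on the route carries a stereocentre that survives to the target, which is achiral.

Step 1
Reactants: 1 methyl 2-(3,5-dimethoxyphenyl)acetate
Product: 2 methyl 2-(2-formyl-3,5-dimethoxyphenyl)acetate
Conditions: POCl3, DMF, 0 °C → 60 °C; then H2O
Reagents that add atoms: N,N-dimethylformamide CN(C)C=O; water O
Why: Vilsmeier–Haack formylation should go to C2, which is ortho and para to the two methoxy groups and less crowded than C4 between them.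

Step 2
Reactants: 2 methyl 2-(2-formyl-3,5-dimethoxyphenyl)acetate
Product: 4 methyl 2-(2-hydroxy-3,5-dimethoxyphenyl)acetate, via aryl formate 3 (not isolated)
Conditions: mCPBA, CH2Cl2, 0 °C → rt; then Et3N (cat.), MeOH, rt
Reagents that add atoms: 3-chloroperoxybenzoic acid OOC(=O)c1cccc(Cl)c1
Why: Baeyer–Villiger oxidation (Dakin type) of the electron-rich benzaldehyde proceeds by aryl migration to the aryl formate, which methanol cleaves to the phenol.

Step 3
Reactants: 4 methyl 2-(2-hydroxy-3,5-dimethoxyphenyl)acetate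
Product: 6 2-(2,3,5-trimethoxyphenyl)acetic acid, via methyl ester 5 (not isolated)
Conditions: MeI, K2CO3, DMF, rt; then NaOH, H2O/MeOH, 60 °C; then HCl
Reagents that add atoms: iodomethane CI; sodium hydroxide [Na+].[OH-]
Why: Williamson O-methylation of the phenoxide and saponification of the ester in one pot give the arylacetic acid that carries the complete 1,2,4-trioxygenation of ring B.

Step 4
Reactants: 6 2-(2,3,5-trimethoxyphenyl)acetic acid; 7 methyl acetoacetate
Product: 9 methyl 2-acetyl-3-oxo-4-(2,3,5-trimethoxyphenyl)butanoate, via acid chloride 8 (not isolated)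
Conditions: (COCl)2, DMF (cat.), CH2Cl2, 0 °C → rt; evaporate; then 7, MgCl2, pyridine, CH2Cl2, 0 °C → rt; 1 M HCl
Reagents that add atoms: none
Why: C-acylation of the magnesium enolate of a β-keto ester by an acid chloride gives the 2-acylacetoacetate, the chelated enolate suppressing O-acylation.

Step 5
Reactants: 9 methyl 2-acetyl-3-oxo-4-(2,3,5-trimethoxyphenyl)butanoate
Product: 10 methyl 3-hydroxy-5,6,8-trimethoxy-1-methylnaphthalene-2-carboxylate
Conditions: MeSO3H, CH2Cl2, 0 °C → rt
Reagents that add atoms: none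
Why: Intramolecular Friedel–Crafts cyclodehydration (Bradsher type) should occur at the only free position ortho to the side chain, which is ortho and para to methoxy groups, on the acetyl carbonyl in preference to the ester, and loss of water with enolisation gives ring A with C1–Me, C2–CO2Me and C3–OH.

Step 6
Reactants: 10 methyl 3-hydroxy-5,6,8-trimethoxy-1-methylnaphthalene-2-carboxylate
Product: 11 methyl 3,5,6,8-tetramethoxy-1-methylnaphthalene-2-carboxylate
Conditions: MeI, K2CO3, DMF, 50 °C
Reagents that add atoms: iodomethane CI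
Why: Williamson O-methylation of the hydrogen-bonded naphthol proceeds with carbonate in a dipolar aprotic solvent.

Step 7
Reactants: 11 methyl 3,5,6,8-tetramethoxy-1-methylnaphthalene-2-carboxylate
Product: 12 (3,5,6,8-tetramethoxy-1-methylnaphthalen-2-yl)methanol
Conditions: iBu2AlH, CH2Cl2, −78 °C → 0 °C; aq. KNaC4H4O6
Reagents that add atoms: none
Why: Hydride reduction of the ester to the primary alcohol, the small hydride donor reaching the carbonyl group between C1–Me and C3–OMe.

Step 8
Reactants: 12 (3,5,6,8-tetramethoxy-1-methylnaphthalen-2-yl)methanol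
Product: 13 3,5,6,8-tetramethoxy-1-methylnaphthalene-2-carbaldehyde
Conditions: MnO2, CH2Cl2, rt
Reagents that add atoms: none
Why: MnO2 oxidation of a benzylic-type alcohol stops at the aldehyde.

Step 9
Reactants: 14 methyl glycolate
Product: 15 methyl 2-[(triisopropylsilyl)oxy]acetate
Conditions: iPr3SiCl, imidazole, DMF, rt
Reagents that add atoms: chlorotriisopropylsilane CC(C)[Si](Cl)(C(C)C)C(C)C
Why: Silylation of a primary alcohol with a silyl chloride and imidazole is routine, and the bulky group is chosen for its stability to base and its shielding of the adjacent CH2.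

Step 10
Reactants: 16 pentane-2,4-dione; 15 methyl 2-[(triisopropylsilyl)oxy]acetate
Product: 18 1-[(triisopropylsilyl)oxy]heptane-2,4,6-trione, via dilithium dianion of pentane-2,4-dione 17 (not isolated)
Conditions: LiN(iPr)2 (2 equiv), THF, −78 °C → 0 °C; then 15, −78 °C → 0 °C; AcOH
Reagents that add atoms: none
Why: Claisen acylation of the dianion of a 1,3-diketone takes place at the more basic terminal carbanion and gives the 1,3,5-triketone.

Step 11
Reactants: 18 1-[(triisopropylsilyl)oxy]heptane-2,4,6-trione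
Product: 19 2-methyl-6-{[(triisopropylsilyl)oxy]methyl}-4H-pyran-4-one
Conditions: CF3CO2H, CH2Cl2, 0 °C → rt
Reagents that add atoms: none
Why: Acid-catalysed cyclodehydration of a 1,3,5-triketone to the 4-pyrone is facile, and a primary triisopropylsilyl ether should tolerate brief exposure to CF3CO2H.

Step 12
Reactants: 19 2-methyl-6-{[(triisopropylsilyl)oxy]methyl}-4H-pyran-4-one; 13 3,5,6,8-tetramethoxy-1-methylnaphthalene-2-carbaldehyde
Product: 21 2-[2-hydroxy-2-(3,5,6,8-tetramethoxy-1-methylnaphthalen-2-yl)ethyl]-6-{[(triisopropylsilyl)oxy]methyl}-4H-pyran-4-one (racemic), via lithiated pyrone 20 (not isolated)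
Conditions: LiN(SiMe3)2, THF, −78 °C; then 13, −78 °C; AcOH, −78 °C
Reagents that add atoms: none
Why: Vinylogous (lateral) deprotonation of the pyrone 2-methyl group and aldol addition to the aldehyde; the methyl group should be deprotonated in preference to the silyl-shielded CH2O group, and the new carbinol centre forms as a racemate that the next step removes.

Step 13
Reactants: 21 2-[2-hydroxy-2-(3,5,6,8-tetramethoxy-1-methylnaphthalen-2-yl)ethyl]-6-{[(triisopropylsilyl)oxy]methyl}-4H-pyran-4-one
Product: 22 2-[2-oxo-2-(3,5,6,8-tetramethoxy-1-methylnaphthalen-2-yl)ethyl]-6-{[(triisopropylsilyl)oxy]methyl}-4H-pyran-4-one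
Conditions: Dess–Martin periodinane, CH2Cl2, 0 °C → rt
Reagents that add atoms: none
Why: Dess–Martin oxidation converts the secondary alcohol into the ketone under near-neutral conditions that avoid dehydration to the styrylpyrone.

Step 14
Reactants: 22 2-[2-oxo-2-(3,5,6,8-tetramethoxy-1-methylnaphthalen-2-yl)ethyl]-6-{[(triisopropylsilyl)oxy]methyl}-4H-pyran-4-one
Product: 25 [2,4-dihydroxy-6-{[(triisopropylsilyl)oxy]methyl}phenyl](3,5,6,8-tetramethoxy-1-methylnaphthalen-2-yl)methanone, via open-chain tetraketone 23 (not isolated), via cyclic ketol 24 (not isolated)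
Conditions: KOH, MeOH/H2O, 45 °C, N2; then 1 M HCl, 0 °C
Reagents that add atoms: none
Why: Hydroxide adds to C2 or C6 of the 4-pyrone and the ring opens reversibly to the 1,3,5,7-tetraketone 23, present as its enolates. C1', flanked by the C2' carbonyl and the naphthyl ketone, adds to the C6' carbonyl in a 6-exo-trig aldol (enolexo if the naphthoyl oxygen carries the charge, enolendo if the C2' oxygen does, both allowed) to give ketol 24, and loss of water with enolisation at C2' and C4' gives the resorcinol, aromatisation making the sequence irreversible. The closest known reaction type is the base-induced conversion of 2,6-disubstituted 4-pyrones, as stable carriers of 1,3,5-tricarbonyl chains, into resorcinols. Ring C is the only ring closed and no stereocentre remains, since those of 24 are lost on aromatisation. The step needs regioselectivity among the conceivable six-membered aldols: C3' has no carbonyl within six-ring reach and C5' could only add to the naphthyl ketone, which is flanked by C1–Me and C3–OMe and twisted out of plane, while the silyloxymethyl carbon is singly activated and shielded by the silyl group. The silyl ether and the aryl methyl ethers should be inert to hydroxide at this temperature.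

Step 15
Reactants: 25 [2,4-dihydroxy-6-{[(triisopropylsilyl)oxy]methyl}phenyl](3,5,6,8-tetramethoxy-1-methylnaphthalen-2-yl)methanone
Product: 26 [2,4-dimethoxy-6-{[(triisopropylsilyl)oxy]methyl}phenyl](3,5,6,8-tetramethoxy-1-methylnaphthalen-2-yl)methanone
Conditions: MeI, K2CO3, DMF, 40 °C
Reagents that add atoms: iodomethane CI
Why: Williamson O-methylation of both phenols, including the hydrogen-bonded C2' hydroxyl, caps ring C for the carbanion chemistry that follows.

Step 16
Reactants: 26 [2,4-dimethoxy-6-{[(triisopropylsilyl)oxy]methyl}phenyl](3,5,6,8-tetramethoxy-1-methylnaphthalen-2-yl)methanone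
Product: 27 [2-(hydroxymethyl)-4,6-dimethoxyphenyl](3,5,6,8-tetramethoxy-1-methylnaphthalen-2-yl)methanone
Conditions: Bu4NF, AcOH, THF, 0 °C → rt
Reagents that add atoms: none
Why: Fluoride-mediated cleavage of the Si–O bond frees the benzylic alcohol without touching the aryl methyl ethers or the ketone, acetic acid buffering the alkoxide.

Step 17
Reactants: 27 [2-(hydroxymethyl)-4,6-dimethoxyphenyl](3,5,6,8-tetramethoxy-1-methylnaphthalen-2-yl)methanone
Product: 28 [2-(bromomethyl)-4,6-dimethoxyphenyl](3,5,6,8-tetramethoxy-1-methylnaphthalen-2-yl)methanone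
Conditions: CBr4, PPh3, CH2Cl2, 0 °C
Reagents that add atoms: tetrabromomethane BrC(Br)(Br)Br
Why: Appel bromination converts the primary benzylic alcohol into the bromide under neutral conditions by SN2 displacement of the alkoxyphosphonium ion.

Step 18
Reactants: 28 [2-(bromomethyl)-4,6-dimethoxyphenyl](3,5,6,8-tetramethoxy-1-methylnaphthalen-2-yl)methanone
Product: 29 methyl 2-[3,5-dimethoxy-2-(3,5,6,8-tetramethoxy-1-methylnaphthalene-2-carbonyl)phenyl]acetate
Conditions: CO (1 atm), MeOH, Pd(PPh3)2Cl2 (cat.), iPr2NEt, THF, 50 °C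
Reagents that add atoms: carbon monoxide [C-]#[O+]; methanol CO
Why: Palladium-catalysed methoxycarbonylation of a benzylic bromide (oxidative addition to zerovalent palladium, CO insertion, methanolysis of the acyl complex) gives the arylacetate and adds the carbon that becomes C6 of the pyranone.

Step 19
Reactants: 29 methyl 2-[3,5-dimethoxy-2-(3,5,6,8-tetramethoxy-1-methylnaphthalene-2-carbonyl)phenyl]acetate; 7 methyl acetoacetate
Product: 31 methyl 6-[3,5-dimethoxy-2-(3,5,6,8-tetramethoxy-1-methylnaphthalene-2-carbonyl)phenyl]-3,5-dioxohexanoate, via dilithium dianion of methyl acetoacetate 30 (not isolated)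
Conditions: 7, LiN(iPr)2 (2 equiv per 7, dianion in excess), THF, 0 °C; then 29, −78 °C → 0 °C; AcOH
Reagents that add atoms: none
Why: Claisen acylation of the acetoacetate dianion at its terminal carbon by the methyl ester gives the 3,5-dioxo ester; excess dianion compensates for reversible enolisation of the arylacetate, and the tetra-ortho-substituted diaryl ketone is too hindered to be attacked.

Step 20
Reactants: 31 methyl 6-[3,5-dimethoxy-2-(3,5,6,8-tetramethoxy-1-methylnaphthalene-2-carbonyl)phenyl]-3,5-dioxohexanoate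
Product: 32 6-{[3,5-dimethoxy-2-(3,5,6,8-tetramethoxy-1-methylnaphthalene-2-carbonyl)phenyl]methyl}-4-hydroxy-2H-pyran-2-one
Conditions: DBU, toluene, rt → 60 °C; then 1 M HCl
Reagents that add atoms: none
Why: Base-mediated lactonisation of the 3,5-dioxo ester (enol oxygen of the C5 ketone onto the ester) gives the 4-hydroxy-2-pyranone, a six-membered acyl substitution that should outrun aldol attack on the hindered diaryl ketone.

Step 21
Reactants: 32 6-{[3,5-dimethoxy-2-(3,5,6,8-tetramethoxy-1-methylnaphthalene-2-carbonyl)phenyl]methyl}-4-hydroxy-2H-pyran-2-one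
Product: 34 6-{[3,5-dihydroxy-2-(3,6-dihydroxy-1-methyl-5,8-dioxo-5,8-dihydronaphthalene-2-carbonyl)phenyl]methyl}-4-hydroxy-2H-pyran-2-one (target), via 5,6,8-trihydroxynaphthalene 33 (not isolated)
Conditions: BBr3, CH2Cl2, −78 °C → rt; then H2O, air, rt
Reagents that add atoms: none
Why: BBr3 cleaves all six aryl methyl ethers (Lewis acid-mediated demethylation), and the 5,6,8-trihydroxynaphthalene so formed is a hydroxyhydroquinone that autoxidises in air to the 6-hydroxy-5,8-quinone, while the resorcinol, the C3 phenol and the pyranone are not oxidised.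

Compound list

1 | methyl 2-(3,5-dimethoxyphenyl)acetate | COC(=O)Cc1cc(OC)cc(OC)c1 | starting material
2 | methyl 2-(2-formyl-3,5-dimethoxyphenyl)acetate | COC(=O)Cc1cc(OC)cc(OC)c1C=O | intermediate
3 | methyl 2-[2-(formyloxy)-3,5-dimethoxyphenyl]acetate (aryl formate, not isolated) | COC(=O)Cc1cc(OC)cc(OC)c1OC=O | intermediate
4 | methyl 2-(2-hydroxy-3,5-dimethoxyphenyl)acetate | COC(=O)Cc1cc(OC)cc(OC)c1O | intermediate
5 | methyl 2-(2,3,5-trimethoxyphenyl)acetate (not isolated) | COC(=O)Cc1cc(OC)cc(OC)c1OC | intermediate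
6 | 2-(2,3,5-trimethoxyphenyl)acetic acid | OC(=O)Cc1cc(OC)cc(OC)c1OC | intermediate
7 | methyl acetoacetate | COC(=O)CC(C)=O | starting material
8 | 2-(2,3,5-trimethoxyphenyl)acetyl chloride (not isolated) | ClC(=O)Cc1cc(OC)cc(OC)c1OC | intermediate
9 | methyl 2-acetyl-3-oxo-4-(2,3,5-trimethoxyphenyl)butanoate (enolised, no fixed stereocentre) | COC(=O)C(C(C)=O)C(=O)Cc1cc(OC)cc(OC)c1OC | intermediate
10 | methyl 3-hydroxy-5,6,8-trimethoxy-1-methylnaphthalene-2-carboxylate | COC(=O)c1c(C)c2c(OC)cc(OC)c(OC)c2cc1O | intermediate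
11 | methyl 3,5,6,8-tetramethoxy-1-methylnaphthalene-2-carboxylate | COC(=O)c1c(C)c2c(OC)cc(OC)c(OC)c2cc1OC | intermediate
12 | (3,5,6,8-tetramethoxy-1-methylnaphthalen-2-yl)methanol | OCc1c(C)c2c(OC)cc(OC)c(OC)c2cc1OC | intermediate
13 | 3,5,6,8-tetramethoxy-1-methylnaphthalene-2-carbaldehyde | O=Cc1c(C)c2c(OC)cc(OC)c(OC)c2cc1OC | intermediate
14 | methyl glycolate | COC(=O)CO | starting material
15 | methyl 2-[(triisopropylsilyl)oxy]acetate | COC(=O)CO[Si](C(C)C)(C(C)C)C(C)C | intermediate
16 | pentane-2,4-dione | CC(=O)CC(C)=O | starting material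
17 | dilithium dianion of pentane-2,4-dione (not isolated) | C=C(O[Li])C=C(C)O[Li] | intermediate
18 | 1-[(triisopropylsilyl)oxy]heptane-2,4,6-trione | CC(=O)CC(=O)CC(=O)CO[Si](C(C)C)(C(C)C)C(C)C | intermediate
19 | 2-methyl-6-{[(triisopropylsilyl)oxy]methyl}-4H-pyran-4-one | CC1=CC(=O)C=C(CO[Si](C(C)C)(C(C)C)C(C)C)O1 | intermediate
20 | 2-(lithiomethyl)-6-{[(triisopropylsilyl)oxy]methyl}-4H-pyran-4-one (not isolated) | [Li]CC1=CC(=O)C=C(CO[Si](C(C)C)(C(C)C)C(C)C)O1 | intermediate
21 | 2-[2-hydroxy-2-(3,5,6,8-tetramethoxy-1-methylnaphthalen-2-yl)ethyl]-6-{[(triisopropylsilyl)oxy]methyl}-4H-pyran-4-one (racemic) | Cc1c(C(O)CC3=CC(=O)C=C(CO[Si](C(C)C)(C(C)C)C(C)C)O3)c(OC)cc2c(OC)c(OC)cc(OC)c12 | intermediate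
22 | 2-[2-oxo-2-(3,5,6,8-tetramethoxy-1-methylnaphthalen-2-yl)ethyl]-6-{[(triisopropylsilyl)oxy]methyl}-4H-pyran-4-one | Cc1c(C(=O)CC3=CC(=O)C=C(CO[Si](C(C)C)(C(C)C)C(C)C)O3)c(OC)cc2c(OC)c(OC)cc(OC)c12 | intermediate
23 | 1-(3,5,6,8-tetramethoxy-1-methylnaphthalen-2-yl)-8-[(triisopropylsilyl)oxy]octane-1,3,5,7-tetraone (as enolates, not isolated) | Cc1c(C(=O)CC(=O)CC(=O)CC(=O)CO[Si](C(C)C)(C(C)C)C(C)C)c(OC)cc2c(OC)c(OC)cc(OC)c12 | intermediate
24 | 5-hydroxy-4-(3,5,6,8-tetramethoxy-1-methylnaphthalene-2-carbonyl)-5-{[(triisopropylsilyl)oxy]methyl}cyclohexane-1,3-dione (mixture of stereoisomers, not isolated) | Cc1c(C(=O)C3C(=O)CC(=O)CC3(O)CO[Si](C(C)C)(C(C)C)C(C)C)c(OC)cc2c(OC)c(OC)cc(OC)c12 | intermediate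
25 | [2,4-dihydroxy-6-{[(triisopropylsilyl)oxy]methyl}phenyl](3,5,6,8-tetramethoxy-1-methylnaphthalen-2-yl)methanone | Cc1c(C(=O)c3c(O)cc(O)cc3CO[Si](C(C)C)(C(C)C)C(C)C)c(OC)cc2c(OC)c(OC)cc(OC)c12 | intermediate
26 | [2,4-dimethoxy-6-{[(triisopropylsilyl)oxy]methyl}phenyl](3,5,6,8-tetramethoxy-1-methylnaphthalen-2-yl)methanone | Cc1c(C(=O)c3c(OC)cc(OC)cc3CO[Si](C(C)C)(C(C)C)C(C)C)c(OC)cc2c(OC)c(OC)cc(OC)c12 | intermediate
27 | [2-(hydroxymethyl)-4,6-dimethoxyphenyl](3,5,6,8-tetramethoxy-1-methylnaphthalen-2-yl)methanone | Cc1c(C(=O)c3c(OC)cc(OC)cc3CO)c(OC)cc2c(OC)c(OC)cc(OC)c12 | intermediate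
28 | [2-(bromomethyl)-4,6-dimethoxyphenyl](3,5,6,8-tetramethoxy-1-methylnaphthalen-2-yl)methanone | Cc1c(C(=O)c3c(OC)cc(OC)cc3CBr)c(OC)cc2c(OC)c(OC)cc(OC)c12 | intermediate
29 | methyl 2-[3,5-dimethoxy-2-(3,5,6,8-tetramethoxy-1-methylnaphthalene-2-carbonyl)phenyl]acetate | Cc1c(C(=O)c3c(OC)cc(OC)cc3CC(=O)OC)c(OC)cc2c(OC)c(OC)cc(OC)c12 | intermediate
30 | dilithium dianion of methyl acetoacetate (not isolated) | C=C(O[Li])C=C(OC)O[Li] | intermediate
31 | methyl 6-[3,5-dimethoxy-2-(3,5,6,8-tetramethoxy-1-methylnaphthalene-2-carbonyl)phenyl]-3,5-dioxohexanoate | Cc1c(C(=O)c3c(OC)cc(OC)cc3CC(=O)CC(=O)CC(=O)OC)c(OC)cc2c(OC)c(OC)cc(OC)c12 | intermediate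
32 | 6-{[3,5-dimethoxy-2-(3,5,6,8-tetramethoxy-1-methylnaphthalene-2-carbonyl)phenyl]methyl}-4-hydroxy-2H-pyran-2-one | Cc1c(C(=O)c3c(OC)cc(OC)cc3Cc3cc(O)cc(=O)o3)c(OC)cc2c(OC)c(OC)cc(OC)c12 | intermediate
33 | 6-{[3,5-dihydroxy-2-(3,5,6,8-tetrahydroxy-1-methylnaphthalene-2-carbonyl)phenyl]methyl}-4-hydroxy-2H-pyran-2-one (not isolated) | Cc1c(C(=O)c3c(O)cc(O)cc3Cc3cc(O)cc(=O)o3)c(O)cc2c(O)c(O)cc(O)c12 | intermediate
34 | 6-{[3,5-dihydroxy-2-(3,6-dihydroxy-1-methyl-5,8-dioxo-5,8-dihydronaphthalene-2-carbonyl)phenyl]methyl}-4-hydroxy-2H-pyran-2-one (CNP0141484.0, achiral) | Cc1c(C(=O)c2c(O)cc(O)cc2Cc2cc(O)cc(=O)o2)c(O)cc2c1C(=O)C=C(O)C2=O | target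

Total step count: 21. Longest linear sequence: 18 steps (steps 1–8, then 12–21); the pyrone branch (steps 9–11) joins at step 12.

Steps most likely to fail

1. Step 14. The ring-opened polyketone may fragment by retro-Claisen attack of hydroxide or methoxide, or may reclose to the pyrone faster than C1' adds to C6', so that conversion to the arene stalls. The fallback sets out from aldehyde 13 and comes back at 26; it makes the diaryl ketone by aryl–carbonyl bond formation instead of building ring C. Commercial 3,5-dimethoxybenzyl alcohol would be brominated with N-bromosuccinimide at the position between CH2OH and a methoxy group to give (2-bromo-3,5-dimethoxyphenyl)methanol F1. Silylation (iPr3SiCl, imidazole) would give [(2-bromo-3,5-dimethoxyphenyl)methoxy]triisopropylsilane F2. Bromine–lithium exchange (n-BuLi, THF, −78 °C) would give [2,4-dimethoxy-6-{[(triisopropylsilyl)oxy]methyl}phenyl]lithium F3, which should add to 13 to give the racemic carbinol [2,4-dimethoxy-6-{[(triisopropylsilyl)oxy]methyl}phenyl](3,5,6,8-tetramethoxy-1-methylnaphthalen-2-yl)methanol F4. Dess–Martin oxidation of F4 gives 26.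

2. Step 19. Proton transfer from the acidic arylacetate CH2 to the strongly basic dianion may outpace acyl substitution, so that the ester is returned on work-up. The fallback sets out from 29 and comes back at 32; it pairs a stronger acyl donor with a much weaker base and closes the pyranone thermally. LiOH hydrolysis of 29 would give 2-[3,5-dimethoxy-2-(3,5,6,8-tetramethoxy-1-methylnaphthalene-2-carbonyl)phenyl]acetic acid F5. 1,1'-Carbonyldiimidazole would convert F5 into the acyl imidazole 1-(1H-imidazol-1-yl)-2-[3,5-dimethoxy-2-(3,5,6,8-tetramethoxy-1-methylnaphthalene-2-carbonyl)phenyl]ethan-1-one F6. Acylation of the lithium dienolate of 2,2,6-trimethyl-4H-1,3-dioxin-4-one (LiN(SiMe3)2, THF, −78 °C) at its terminal carbon would give 6-{3-[3,5-dimethoxy-2-(3,5,6,8-tetramethoxy-1-methylnaphthalene-2-carbonyl)phenyl]-2-oxopropyl}-2,2-dimethyl-4H-1,3-dioxin-4-one F7. Heating F7 in toluene at 110 °C should expel acetone by retro-[4+2] reaction, and the acylketene is trapped by the enol oxygen of the side-chain ketone to give 32.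

3. Step 21. Cleavage of six ethers may stop short, or the long exposure to the Lewis acid may promote condensation at the diaryl ketone before all groups are off. The fallback sets out from 32 and comes back at 34; it unmasks ring B oxidatively first, so that the Lewis acid has less to do. (NH4)2Ce(NO3)6 in MeCN/H2O at 0 °C should demethylate the para-dimethoxy pair at C5 and C8 oxidatively to give 6-{[3,5-dimethoxy-2-(3,6-dimethoxy-1-methyl-5,8-dioxo-5,8-dihydronaphthalene-2-carbonyl)phenyl]methyl}-4-hydroxy-2H-pyran-2-one F8. Any isomeric ortho-quinone would converge, since both give the same hydroxyquinone after demethylation. A shorter BBr3 treatment (CH2Cl2, −78 °C → 0 °C) then removes the four remaining methyl groups to give 34.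

Further compounds

F1 | step 14 | (2-bromo-3,5-dimethoxyphenyl)methanol | OCc1cc(OC)cc(OC)c1Br
F2 | step 14 | [(2-bromo-3,5-dimethoxyphenyl)methoxy]triisopropylsilane | CC(C)[Si](OCc1cc(OC)cc(OC)c1Br)(C(C)C)C(C)C
F3 | step 14 | [2,4-dimethoxy-6-{[(triisopropylsilyl)oxy]methyl}phenyl]lithium | [Li]c1c(OC)cc(OC)cc1CO[Si](C(C)C)(C(C)C)C(C)C
F4 | step 14 | [2,4-dimethoxy-6-{[(triisopropylsilyl)oxy]methyl}phenyl](3,5,6,8-tetramethoxy-1-methylnaphthalen-2-yl)methanol (racemic) | Cc1c(C(O)c3c(OC)cc(OC)cc3CO[Si](C(C)C)(C(C)C)C(C)C)c(OC)cc2c(OC)c(OC)cc(OC)c12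
F5 | step 19 | 2-[3,5-dimethoxy-2-(3,5,6,8-tetramethoxy-1-methylnaphthalene-2-carbonyl)phenyl]acetic acid | Cc1c(C(=O)c3c(OC)cc(OC)cc3CC(=O)O)c(OC)cc2c(OC)c(OC)cc(OC)c12
F6 | step 19 | 1-(1H-imidazol-1-yl)-2-[3,5-dimethoxy-2-(3,5,6,8-tetramethoxy-1-methylnaphthalene-2-carbonyl)phenyl]ethan-1-one | Cc1c(C(=O)c3c(OC)cc(OC)cc3CC(=O)n4ccnc4)c(OC)cc2c(OC)c(OC)cc(OC)c12
F7 | step 19 | 6-{3-[3,5-dimethoxy-2-(3,5,6,8-tetramethoxy-1-methylnaphthalene-2-carbonyl)phenyl]-2-oxopropyl}-2,2-dimethyl-4H-1,3-dioxin-4-one | Cc1c(C(=O)c3c(OC)cc(OC)cc3CC(=O)CC4=CC(=O)OC(C)(C)O4)c(OC)cc2c(OC)c(OC)cc(OC)c12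
F8 | step 21 | 6-{[3,5-dimethoxy-2-(3,6-dimethoxy-1-methyl-5,8-dioxo-5,8-dihydronaphthalene-2-carbonyl)phenyl]methyl}-4-hydroxy-2H-pyran-2-one | Cc1c(C(=O)c3c(OC)cc(OC)cc3Cc4cc(O)cc(=O)o4)c(OC)cc2c1C(=O)C=C(OC)C2=O
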